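The rate constants are assumed; the result is computed.

in all of them: fresh partner 1.10 equiv (in portions, 3); gas 0.41 mM (held); time 4.0 s

| flask | starting material | remark |
|---|---|---|
| north-east | 2.5 × 10⁻⁴ M | the portions of fresh partner follow each other after 0.50 s, the first at the start |
| north | 5.0 × 10⁻⁴ M | the portions of fresh partner follow each other after 0.50 s, the first at the start |
| south-west | 0.0010 M | the portions of fresh partner follow each other after 0.50 s, the first at the start |
| west | 0.0020 M | the portions of fresh partner follow each other after 0.50 s, the first at the start |
| east | 0.0040 M | the portions of fresh partner follow each other after 0.50 s, the first at the start |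

    starting material + coupling partner → open intermediate (k1 = 1830 M⁻¹ s⁻¹)
    open intermediate + second intermediate → target (k2 = 7380 M⁻¹ s⁻¹)
    starting material + target → side product (k3 = 42.6 M⁻¹ s⁻¹)
    coupling partner + fresh partner → second intermediate (k4 = 17800 M⁻¹ s⁻¹)
    gas ⇌ coupling partner, rate k5*(csat - [coupling partner]) (k5 = 0.808 s⁻¹, csat = 0.41 mM)

- a species is counted by the starting material in it: one side product counts as two
- at the start none of coupling partner is dissolved
- "hardly changes" means that all values lie within two and a half points (for a concentration: within two and a half percent of the largest)
- run time (north-east): 4.0 s

- [target] at the end for north-east, north, south-west, west, east, in this order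
- how the row runs (hardly changes / falls all the way / falls, then rises / rises all the way / rises, then falls)

Start from what is slow. Gas enters a liquid empty of coupling partner at 0.331 mM s⁻¹, and less as coupling partner builds up, and each bit of coupling partner then has two takers, fresh partner and starting material. So I turn the constants into times, counting the portions as one charge, since the last one is in by 1.00 s. I add one time of my own: how long the gas, at that rate, takes to supply one coupling partner for each fresh partner charged. This is the pay-off time, 0.830 s in north-east and 13.3 s in east.

| Time at the charged amounts | north-east | east |
|---|---|---|
| half-life of coupling partner against fresh partner | 0.142 s | 0.00885 s |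
| half-life of coupling partner against starting material | 1.52 s | 0.0947 s |
| half-life of target against starting material | 65.1 s | 4.07 s |
| pay-off time | 0.830 s | 13.3 s |

Read the first two rows against each other: in both columns, at the charged amounts, fresh partner takes coupling partner ten times faster than starting material does, so I expect the gas to pay fresh partner first. The third row is long against the run in north-east, but close to it in east, so I expect the side step to count for more in east than in north-east.

The last row gives the shape. By this reckoning, after the pay-off the run has 3.17 s left in north-east, while in east the pay-off time is longer than the run. Starting material grows with the charge and the time left shrinks with it, so I score their product, charge times time left. That is largest at a charge of 6.02 × 10⁻⁴ M, where the pay-off time is half the run. That charge lies above the north-east charge and below the east charge, so I expect the row to run rises, then falls, and I commit to that peak, not to five values.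

The forecast gives 1.600 × 10⁻⁴ M, 2.600 × 10⁻⁴ M, 1.900 × 10⁻⁴ M, 1.350 × 10⁻⁴ M and 9.000 × 10⁻⁵ M, so rises, then falls, saying that at high loading “the fast reaction with fresh partner takes most of the coupling partner”.

The flask gives 1.39 × 10⁻⁴ M, 2.12 × 10⁻⁴ M, 1.83 × 10⁻⁴ M, 1.39 × 10⁻⁴ M and 1.09 × 10⁻⁴ M, so rises, then falls.

In north-east the pay-off time of 0.830 s is shorter than the run, and at 4.00 s fresh partner stands at 0 % of its charge, coupling partner at 3.08 × 10⁻⁴ M and target at 55.6 % of the starting material charged. In west the pay-off time of 6.64 s is longer than the run, and at 4.00 s fresh partner still stands at 49.7 % of its charge, coupling partner at 1.39 × 10⁻⁵ M and target at 6.93 %, while the row turns, as read, at 5.9 × 10⁻⁴ M.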